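The nucleophile is spent on two counts: each target takes one nucleophile, and the acid set free with it can take another as protonated nucleophile.

| flask | electrophile | nucleophile | remark | time |
|---|---|---|---|---|
| dusk | 0.38 M | 2.28 M | run made earlier |  |
| spring | 1.6 M | 2.28 M | run made earlier |  |
| summer | 1.9 M | 1.1 M | run made earlier |  |
| Friday's | 1.9 M | 0.800 M |  | 20 min |
| Tuesday's | 0.60 M | 2.28 M |  | 20 min |
| Monday's | 1.9 M | 2.28 M |  | 20 min |
| Thursday's | 1.0 M | 1.50 M |  | 20 min |
| Wednesday's | 1.9 M | 1.20 M |  | 20 min |

| run | time / min | target / % |
|---|---|---|
| dusk | 1.50 | 34.7 |
| dusk | 2.50 | 49.7 |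
| dusk | 4.00 | 64.5 |
| dusk | 6.00 | 77.9 |
| dusk | 8.00 | 86.8 |
| dusk | 12.0 | 95.0 |
| dusk | 20.0 | 98.1 |
| spring | 3.00 | 43.7 |
| spring | 6.00 | 57.0 |
| spring | 8.00 | 62.4 |
| spring | 12.0 | 67.2 |
| spring | 15.0 | 70.9 |
| spring | 20.0 | 75.7 |
| summer | 4.00 | 24.6 |
| summer | 8.00 | 30.0 |
| summer | 12.0 | 34.5 |
| summer | 15.0 | 35.3 |
| summer | 20.0 | 39.7 |

(standard deviation of a reading: 0.5 percentage points)

- all flasks from highest to lowest amount of target, in percent of the electrophile charged, at 20 min (Friday's / Tuesday's / Monday's / Thursday's / Wednesday's)
- the same order at 2.0 min (Friday's / Tuesday's / Monday's / Thursday's / Wednesday's)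
- the amount of target, in percent of the electrophile charged of the flask you put first, at 20 min
- the amount of target, in percent of the electrophile charged of the flask you put last, at 20 min

- what was read earlier has a scatter of 0.5 percentage points, one standard deviation
- steps under discussion: electrophile + nucleophile -> acid set free + target; acid set free -> by-product carried off; nucleophile + acid set free <-> protonated nucleophile

I solve two extreme flasks in my head. Suppose no acid is carried off and every acid set free is bound as protonated nucleophile: free nucleophile then gives out when target reaches half the nucleophile charge, and that level, as a share of the electrophile charged, I call the stall yield, for Friday's 21.1%. The binding step runs both ways, so I take this level as a mark and not as a ceiling. Suppose instead the acid leaves at once: each target costs one nucleophile, and Friday's stops at 42.1%.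

The summer run shows where a real flask stands between these. Its stall yield is 28.9% and its other extreme 57.9%, and it reads 39.7% at 20.0 min. So I compute only the correction, the overshoot above the stall, which summer reads as 0.204 M of target. Friday's has summer's electrophile charge, so I add that reading to its stall and get 31.8%.

The stall yields also give my order. Tuesday's has 190%, which is above the whole charge, so there the electrophile is the limiting reagent, and I expect a little under dusk's 98.1%. Thursday's has 75.0%, Monday's 60.0%, and Wednesday's 31.6%. Monday's with summer's overshoot reaches 70.8%, still less than Thursday's stall, so I put Thursday's ahead.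

The forecast, stepped by hand, gives Tuesday's > Thursday's > Monday's > Wednesday's > Friday's at 20 min and Tuesday's > Monday's > Thursday's > Wednesday's > Friday's at 2.0 min, with 97% for the first and 30% for the last, calling the creep “limited by acid escape”. Its order at 20 min is mine, and its Friday's figure lies a little below mine.

The flasks give Tuesday's > Thursday's > Monday's > Wednesday's > Friday's at 20 min and Tuesday's > Monday's > Thursday's > Wednesday's > Friday's at 2.0 min, with 97.4% first and 30.4% last at 20 min.

    electrophile + nucleophile → acid set free + target (k = 0.00221 /M/s)
    acid set free → by-product carried off (k = 0.00586 /s)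
    nucleophile + acid set free ⇌ protonated nucleophile, settled at all times (K = 55.0 /M)

Friday's stands 9.3 percentage points above its stall yield of 21.1% at 20 min. The same division on Tuesday's flask with 0.57 M of nucleophile gives a stall yield of 47.5%. That flask holds 46.9% of target at 20.0 min, just under its stall yield, with 53% of its electrophile still unbound.

(All runs come from a simulation with made-up constants; the scatter is artificial.)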